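Divide the charge of solid substrate by the pace at which the solid goes, and, as long as that pace holds steady, you have the time the solid lasts. Two chemists dispute that pace for the autumn flask, which is the very flask asked about, followed so far.

- autumn: solid substrate 48 mM; the very flask that is asked about, followed so far
- flask: solid substrate 48 mM; time 15 d

- autumn (time / d: target / %, solid substrate / %): 1.25: 0, 91.4; 2.50: 0.5, 86.7; 4.00: 2.6, 80.9; 5.00: 4.5, 76.4; 6.00: 7.3, 71.4; 8.00: 9.3, 61.4

(readings scatter by 1 percentage point)

- given per volume of solution although it is solid: solid substrate
- at the start none of the solid substrate is in solution
- what has only dissolved of solid substrate counts as not reacted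
- the reaction counts as stopped when no species that holds the solid substrate changes by six tenths of a point or more over the second half of the time

- which holds at 15 d: what has brought the reaction to rest, or that it has not come to rest (for what has run out or reacted, a solid counts together with what of it has only dissolved) (it is still moving / forward and back rates have come level / all of the solid substrate has reacted)
- how much target there is at 15 d, in percent of the solid substrate charged

The first chemist takes the opening reading, a pace of 3.30 mM/d. Dividing the charge by it gives 14.5 d, less than 15 d, so she expects no solid substrate at the end of this flask.

The second chemist answers that the solution starts empty, and that from 2.50 d to 8.00 d the readings fall nearly straight, at a mean pace F of 2.21 mM/d, slower than hers. His solid life L is 21.7 d, the charge divided by F, which is longer than 15 d, so he expects solid left and the flask moving.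

The forecast, reckoned separately, takes his side with “a solid feeding a saturated solution”, lasting about 20 days. It says it is still moving, with 28 % of target, between 21 % and 36 %.

The flask gives it is still moving, with 23.9 % of target.

    starting material → intermediate A (k = 0.0180 /h)
    intermediate A → side product (k = 0.00980 /h)
    starting material → intermediate B (k = 0.0250 /h)
    intermediate B ⇌ intermediate C (K = 0.230, k = 0.0440 /h)
    intermediate C → target (k = 0.0630 /h)
    intermediate C ⇌ intermediate D (K = 2.10, k = 0.0330 /h)
    solid substrate ⇌ starting material, rate k7*(cs7 - [starting material]) while solid is left; crystals form when [starting material] > cs7 (solubility = 4.10 mM, k = 0.0440 /h)

In this flask the half-life of starting material by its step to intermediate B alone is 1.2 d, far shorter than L, and starting material stands at 4.13 % after 1.50 d and 4.32 % after 15.0 d. In this flask the dissolving has 52 % of its turnover up to 15 d behind it at 7.50 d, and 30.9 % of solid substrate still stands at 15.0 d. The first chemist's verdict fits a neighbour flask: with 19 mM of solid substrate and all else held, L is 8.61 d, less than 15 d, and that neighbour flask keeps 0.012 % of its charge, solid or dissolved.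

Readings and results stem from a simulated flask for substances that don't exist, and the scatter is random.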